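Read the four flasks against their neighbour south-east, the one with the smallest partner charge.

| flask | starting material | partner | time | remark |
|---|---|---|---|---|
| south-east | 35 mM | 5.00 mM (in portions, 3) | 40 s | the portions of partner follow each other after 12 s, the first at the start |
| east | 35 mM | 15.0 mM (in portions, 3) | 40 s | the portions of partner follow each other after 12 s, the first at the start |
| north-east | 35 mM | 40.0 mM (in portions, 3) | 40 s | the portions of partner follow each other after 12 s, the first at the start |
| west | 35 mM | 120 mM (in portions, 3) | 40 s | the portions of partner follow each other after 12 s, the first at the start |

    starting material + partner → first product + released group (k1 = 3.0 M⁻¹ s⁻¹)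
    partner + first product → bis adduct + released group (k2 = 2.1 M⁻¹ s⁻¹)
    partner + bis adduct → tris adduct + released group (k3 = 2.4 M⁻¹ s⁻¹)
    first product ⇌ isomer of the product (K4 = 0.60, k4 = 0.11 s⁻¹)
    2 starting material → homo dimer (k5 = 3.4 M⁻¹ s⁻¹)

- percent here means starting material units held: one homo dimer counts as two
- where a step has two of a species, its rate is k times that concentration squared, and two are used at each turn
- "hardly changes" means that all values lie within two and a half points (for a concentration: within two and a half percent of the largest)
- run time (south-east): 40 s

* [first product] at the end for south-east, east, north-east, west, in this order
* the shape of the row from first to last (hardly changes / rises, then falls / falls, then rises / falls all the way / rises all the way)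

Call starting material A and partner B, and reckon the fraction of B left at the end in two ways. First, hold A at its charge: each portion then decays with the constant 0.105 s⁻¹, and the portions keep on average 8.47%.

Second, compare rates at the first moment in south-east. Each unit of A is lost to the homo dimer at g = 0.238 s⁻¹ and to the partner at 0.00500 s⁻¹, so the dimer step is faster by a factor of 47.6. As an approximation, let that step set A. Write u(t) for one plus g·t, so that A is the charge divided by u. A portion added at time τ then keeps (u(τ)/u(t))^σ, where σ = k₁/2k₅ = 0.441 is the selectivity factor of capture against dimerisation.

At the end the portions keep 35.4%, 64.2% and 82.0%. Their mean is the partner survival F, 60.5%. The partner charge does not appear in F, so this reckoning gives east the same figure.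

The two ways part, and the first cheats: the first half-life of A by dimerisation, 4.20 s, is shorter than the run, so A does not stay at its charge.

Now turn F into first product. In south-east, the half-life of first product towards bis adduct, 66 s with the whole charge counted, is longer than the run, so neglect that loss. The isomer relaxes in 3.41 s, shorter than the run, so take 62.5% of the pool as first product. That gives 1.23 mM for south-east and, before any loss to bis adduct, 3.70 mM for east.

The reckoning stops at west. There the first-moment ratio of dimer loss to capture drops to 1.98, and the half-life of first product towards bis adduct, with the whole charge counted, is 2.75 s, shorter than the run. So expect the row to rise, then fall.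

The forecast gives 1.15 mM, 2.9 mM, 3.4 mM and 1 mM, shape rises, then falls, on the ground that “the excess partner carries it on to bis and tris adduct”.

The simulation gives 1.09 mM, 2.37 mM, 2.97 mM and 0.990 mM, shape rises, then falls. In south-east at 40.0 s, the dimer step still uses A at 2.1 times the rate of capture, and the homo dimer holds 86.8%. In south-east at that moment, partner goes into first product at 3.6 times its rate into bis adduct. South-east keeps 60% of its partner against F = 60.5%. East keeps 58% against the same 60.5%.

The constants are assumed; the result is computed.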